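**Plan** (eudesmane-type numbering: ring A = C1–C5 and C10, ring B = C5–C10, C14 = methyl on C10, C15 = CH2O on C4)

1. The orthocinnamate is cut at its three C–O bonds (O4, O6, O15) to a 4,6,15-triol and trimethyl orthocinnamate. C4(O)–C15H2O goes back to a C4 ketone, C6–O to a dienol ether, and C7–H and C9–OH to the enone C9(=O)–C8H=C7(iPr).
2. Ring B is cut at C8–C9 and C6–C7. Its edge C9(=O)–C8H=C7(iPr)–C6H2 is 3-methylbut-1-yne inserted into the acyl–CH2 bond (C9–C6) of a cyclobutanone (C5, C6, C9, C10) fused to ring A. This is possible because C9 is a carbonyl-level carbon on the quaternary C10, C6 is a CH2 on C5, and the isopropyl group sits on the sp2-accessible C7.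
3. The cyclobutanone is cut at C5–C6 and C9–C10: head-to-tail [2+2] photocycloaddition of 1,1-dimethoxyethene to (S)-4-silyloxy-3-methylcyclohex-2-enone (ring A).
4. Forward order: ring A (steps 1–5), cyclobutane (step 6), ring B by two-carbon ring expansion (step 7), C4/C6/C9/C7 adjusted (steps 8–13), cage and deprotection (steps 14–17).
5. Stereochemistry: C1 by CBS reduction; C10 by photocycloaddition anti to the C1 silyloxy group; C5 by equilibration to the trans-decalin; C4 (OsO4) and C6 (singlet oxygen) by attack anti to the axial C10 methyl; C9 by Luche reduction; C7 by C9–OH-directed hydrogenation; the orthoester carbon by the cage.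

Key step: step 7

Remark: the target SMILES is read as a trans-decalin with O1, O9, C14 and C15 on one face and H5, O4, O6 and the C7 isopropyl group on the other; eudesmane names below give numbering only, configuration is as in the SMILES.

Step 1
Reactants: 1 7-methyl-1,4-dioxaspiro[4.5]decan-8-one (racemic)
Product: 2 trimethyl[(7-methyl-1,4-dioxaspiro[4.5]dec-7-en-8-yl)oxy]silane
Conditions: TMSCl, NaI, Et3N, MeCN, rt
Reagents that add atoms: chlorotrimethylsilane, C[Si](C)(C)Cl
Why: soft enolisation with iodotrimethylsilane made in the flask should give the more substituted (thermodynamic) silyl enol ether, which fixes the site of dehydrogenation and erases the stereocentre of racemic 1.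

Step 2
Reactants: 2 trimethyl[(7-methyl-1,4-dioxaspiro[4.5]dec-7-en-8-yl)oxy]silane
Product: 3 7-methyl-1,4-dioxaspiro[4.5]dec-6-en-8-one
Conditions: Pd(OAc)2 (10 mol%), O2 (1 atm), DMSO, rt
Reagents that add atoms: none
Why: Saegusa–Ito oxidation (divalent palladium adds to the enol ether, β-hydride elimination follows, dioxygen turns the catalyst over) should give the α-methyl enone.

Step 3
Reactants: 3 7-methyl-1,4-dioxaspiro[4.5]dec-6-en-8-one
Product: 4 (8S)-7-methyl-1,4-dioxaspiro[4.5]dec-6-en-8-ol
Conditions: (R)-2-methyl-CBS-oxazaborolidine (10 mol%), BH3·SMe2, THF, −20 °C; MeOH quench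
Reagents that add atoms: none
Why: Corey–Bakshi–Shibata reduction in which the α-methylvinyl arm acts as the large group, so the (R)-catalyst should deliver hydride to the face that gives the (S)-allylic alcohol and thereby set C1.

Step 4
Reactants: 4 (8S)-7-methyl-1,4-dioxaspiro[4.5]dec-6-en-8-ol
Product: 5 (8S)-8-(tert-butyldimethylsilyloxy)-7-methyl-1,4-dioxaspiro[4.5]dec-6-ene
Conditions: TBSCl, imidazole, DMF, rt
Reagents that add atoms: tert-butyldimethylsilyl chloride, CC(C)(C)[Si](C)(C)Cl
Why: standard silylation of a secondary allylic alcohol; the silyl ether blocks retro-aldol and elimination pathways later and serves as the steric control element in step 6.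

Step 5
Reactants: 5 (8S)-8-(tert-butyldimethylsilyloxy)-7-methyl-1,4-dioxaspiro[4.5]dec-6-ene
Product: 6 (4S)-4-(tert-butyldimethylsilyloxy)-3-methylcyclohex-2-en-1-one
Conditions: PPTS (cat.), acetone/H2O, 50 °C
Reagents that add atoms: water, O
Why: acid-catalysed hydrolysis of the allylic dioxolane is fast under conditions that should leave the secondary silyl ether, and it unmasks the enone with the methyl group on the β-carbon.

Step 6
Reactants: 6 (4S)-4-(tert-butyldimethylsilyloxy)-3-methylcyclohex-2-en-1-one; 7 1,1-dimethoxyethene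
Product: 9 (5S)-5-(tert-butyldimethylsilyloxy)-6-methylbicyclo[4.2.0]octane-2,7-dione (cis-fused; methyl cis to O5), via dimethyl ketal photoadduct 8 (not isolated)
Conditions: 7 (10 equiv), hν (350 nm, Pyrex), CH2Cl2, −40 °C; then TsOH·H2O (cat.), acetone/H2O, rt
Reagents that add atoms: water, O
Why: enone–alkene [2+2] photocycloaddition, in which the electron-rich ketene acetal should add head-to-tail (acetal carbon to the β-carbon C10) and anti to the C1 silyloxy group, setting the quaternary C10; mild acid then hydrolyses the ketal and equilibrates the ring fusion to cis through the C4 enol.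

Step 7
Reactants: 9 (5S)-5-(tert-butyldimethylsilyloxy)-6-methylbicyclo[4.2.0]octane-2,7-dione; 10 3-methylbut-1-yne
Product: 12 trans-fused 1-(tert-butyldimethylsilyloxy)-15-noreudesm-7-ene-4,9-dione (H5 trans to the C10 methyl), via cis-fused enedione 11 (not isolated)
Conditions: Ni(cod)2 (10 mol%), 1,3-bis(2,6-diisopropylphenyl)imidazol-2-ylidene (10 mol%), toluene, 60 °C, closed vessel, 10 (3 equiv) added slowly by syringe pump; then DBU (0.3 equiv), rt
Reagents that add atoms: none
Why: Proposed new method: zerovalent nickel should couple the alkyne and the strained C9 carbonyl by oxidative cyclisation (the unsubstituted alkyne carbon bonds to C9, the isopropyl-bearing carbon stays on nickel away from the quaternary C10), β-carbon elimination then cleaves C9–C6 to a seven-membered nickelacycle, and C(sp2)–C(sp3) reductive elimination joins C7 to C6, so ring B closes as a formal [4+2] ring expansion of the cyclobutane by the two alkyne carbons. The closest known reaction type is the nickel-catalysed insertion of internal alkynes into the acyl–carbon bond of simple cyclobutanones, together with nickel/carbene-catalysed oxidative cyclisation of terminal alkynes with carbonyl groups; a terminal alkyne and a ring-fused, α-quaternary cyclobutanone have not been shown in the insertion, hence the slow addition of the branched alkyne and the bulky carbene ligand to hold back alkyne oligomerisation. The insertion creates no stereocentre (C7 and C8 are sp2); DBU then resets C5 through the C4 enolate to the trans-fused decalin, which is expected to be the more stable isomer. The step needs regioselectivity in two places, alkyne orientation (secured by the size difference between H and isopropyl) and cleavage of C9–C6 instead of C9–C10 (a primary alkyl–nickel is preferred over a tertiary one), and chemoselectivity for the cyclobutanone over the C4 ketone (only the strained ring can undergo β-carbon elimination).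

Step 8
Reactants: 12 trans-fused 1-(tert-butyldimethylsilyloxy)-15-noreudesm-7-ene-4,9-dione
Product: 13 1-(tert-butyldimethylsilyloxy)eudesma-4(15),7-dien-9-one
Conditions: Ph3PCH3Br, KOtBu, THF, 0 °C to rt
Reagents that add atoms: methyltriphenylphosphonium bromide, C[P+](c1ccccc1)(c1ccccc1)c1ccccc1.[Br-]
Why: Wittig methylenation should take the saturated C4 ketone, because the C9 enone is neopentyl, conjugated and reversibly masked as its dienolate by the basic ylide.

Step 9
Reactants: 13 1-(tert-butyldimethylsilyloxy)eudesma-4(15),7-dien-9-one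
Product: 14 1-(tert-butyldimethylsilyloxy)-4,15-dihydroxyeudesm-7-en-9-one
Conditions: OsO4 (2 mol%), NMO, acetone/H2O, 0 °C to rt
Reagents that add atoms: N-methylmorpholine N-oxide, C[N+]1([O-])CCOCC1; water, O
Why: Upjohn dihydroxylation of the 1,1-disubstituted alkene (the electron-poor enone alkene is left), with OsO4 adding from the face opposite the 1,3-diaxial C10 methyl so that O4 ends equatorial and C15 axial.

Step 10
Reactants: 14 1-(tert-butyldimethylsilyloxy)-4,15-dihydroxyeudesm-7-en-9-one
Product: 15 1-(tert-butyldimethylsilyloxy)-4,9,15-tris(triethylsilyloxy)eudesma-6,8-diene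
Conditions: TESOTf (3.6 equiv), Et3N (6 equiv), CH2Cl2, −78 to 0 °C
Reagents that add atoms: triethylsilyl trifluoromethanesulfonate, CC[Si](CC)(CC)OS(=O)(=O)C(F)(F)F
Why: silyl triflate and amine should silylate both hydroxyls and enolise the enone at the γ-position by loss of the axial C6–H, giving the endocyclic (homoannular) silyl dienol ether rather than the exocyclic isopropylidene isomer.

Step 11
Reactants: 15 1-(tert-butyldimethylsilyloxy)-4,9,15-tris(triethylsilyloxy)eudesma-6,8-diene
Product: 18 1-(tert-butyldimethylsilyloxy)-4,6,15-tris(triethylsilyloxy)eudesm-7-en-9-one (O6 equatorial), via endoperoxide 16 (not isolated), via silyl peroxide 17 (not isolated)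
Conditions: O2, tetraphenylporphyrin (cat.), visible light, CH2Cl2, −78 °C; then PPh3, −78 °C to rt
Reagents that add atoms: dioxygen, O=O
Why: [4+2] cycloaddition of singlet oxygen to the s-cis 1-silyloxy diene from the face opposite the axial C10 methyl and axial C15 should set C6; the bridgehead silyl peroxyketal opens with O-to-O silyl shift to the γ-silylperoxy enone, and PPh3 removes the outer peroxide oxygen (as in the reduction of bis(trimethylsilyl) peroxide to the disiloxane) to leave the C6 silyl ether.

Step 12
Reactants: 18 1-(tert-butyldimethylsilyloxy)-4,6,15-tris(triethylsilyloxy)eudesm-7-en-9-one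
Product: 19 1-(tert-butyldimethylsilyloxy)-4,6,15-tris(triethylsilyloxy)eudesm-7-en-9-ol (O9 cis to the C10 methyl)
Conditions: NaBH4, CeCl3·7H2O, MeOH, −78 °C
Reagents that add atoms: none
Why: Luche 1,2-reduction, in which hydride should enter C9 anti to the adjacent axial C10 methyl (axial attack, unhindered while C7 is still sp2) to give the equatorial alcohol.

Step 13
Reactants: 19 1-(tert-butyldimethylsilyloxy)-4,6,15-tris(triethylsilyloxy)eudesm-7-en-9-ol
Product: 20 1-(tert-butyldimethylsilyloxy)-4,6,15-tris(triethylsilyloxy)eudesman-9-ol (C7 isopropyl axial and cis to O6)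
Conditions: H2 (1–4 atm), [Ir(cod)(PCy3)(py)]PF6 (10 mol%), CH2Cl2, rt
Reagents that add atoms: none
Why: hydroxyl-directed homogeneous hydrogenation, in which the allylic C9–OH binds iridium and both hydrogens are delivered on its face, so H7 should end cis to O9 and the isopropyl group axial; the silyl ethers do not direct.

Step 14
Reactants: 20 1-(tert-butyldimethylsilyloxy)-4,6,15-tris(triethylsilyloxy)eudesman-9-ol
Product: 21 1-(tert-butyldimethylsilyloxy)eudesmane-4,6,9,15-tetrol
Conditions: HF·pyridine, pyridine, THF, 0 °C to rt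
Reagents that add atoms: none
Why: buffered HF·pyridine should cleave the three triethylsilyl ethers much faster than the hindered neopentyl tert-butyldimethylsilyl ether at C1.

Step 15
Reactants: 22 (E)-cinnamonitrile
Product: 24 trimethyl orthocinnamate, via imidate hydrochloride 23 (not isolated)
Conditions: HCl (g), MeOH (1.1 equiv), Et2O, 0 °C; then MeOH (excess), hexane, rt
Reagents that add atoms: methanol, CO
Why: Pinner reaction, in which HCl-promoted addition of methanol to the nitrile gives the imidate salt and its alcoholysis gives the orthoester with precipitation of ammonium chloride.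

Step 16
Reactants: 21 1-(tert-butyldimethylsilyloxy)eudesmane-4,6,9,15-tetrol; 24 trimethyl orthocinnamate
Product: 25 1-O-(tert-butyldimethylsilyl) ether of the target orthocinnamate
Conditions: 24 (1.5 equiv), CSA (5 mol%), CH2Cl2, 4 Å molecular sieves, rt; Et3N quench
Reagents that add atoms: none
Why: acid-catalysed transorthoesterification, in which the primary C15–OH should exchange first and the rigid peri-diequatorial O4/O6 pair then closes the 2,7,8-trioxabicyclo[3.2.1]octane cage with loss of three methanol; the cage fixes the orthoester carbon, and the hindered C9–OH cannot form a cyclic orthoester while O1 is silylated.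

Step 17
Reactants: 25 1-O-(tert-butyldimethylsilyl) ether of the target orthocinnamate
Product: 26 CNP0252898.2
Conditions: TBAF, THF, rt to 40 °C
Reagents that add atoms: none
Why: fluoride cleavage of the silyl ether; the bicyclic orthoester and the styryl group should be stable to basic fluoride.

**Compound list**

1 | 7-methyl-1,4-dioxaspiro[4.5]decan-8-one (racemic) | CC1CC2(CCC1=O)OCCO2 | starting material
2 | trimethyl[(7-methyl-1,4-dioxaspiro[4.5]dec-7-en-8-yl)oxy]silane | CC1=C(O[Si](C)(C)C)CCC2(C1)OCCO2 | intermediate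
3 | 7-methyl-1,4-dioxaspiro[4.5]dec-6-en-8-one | CC1=CC2(CCC1=O)OCCO2 | intermediate
4 | (8S)-7-methyl-1,4-dioxaspiro[4.5]dec-6-en-8-ol | CC1=CC2(CC[C@@H]1O)OCCO2 | intermediate
5 | (8S)-8-(tert-butyldimethylsilyloxy)-7-methyl-1,4-dioxaspiro[4.5]dec-6-ene | CC1=CC2(CC[C@@H]1O[Si](C)(C)C(C)(C)C)OCCO2 | intermediate
6 | (4S)-4-(tert-butyldimethylsilyloxy)-3-methylcyclohex-2-en-1-one | CC1=CC(=O)CC[C@@H]1O[Si](C)(C)C(C)(C)C | intermediate
7 | 1,1-dimethoxyethene | C=C(OC)OC | starting material
8 | (5S)-5-(tert-butyldimethylsilyloxy)-7,7-dimethoxy-6-methylbicyclo[4.2.0]octan-2-one (ring-fusion epimers) | O=C1CC[C@H](O[Si](C)(C)C(C)(C)C)[C@]2(C)C1CC2(OC)OC | intermediate (not isolated)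
9 | (5S)-5-(tert-butyldimethylsilyloxy)-6-methylbicyclo[4.2.0]octane-2,7-dione, cis-fused, methyl cis to O5 | O=C1CC[C@H](O[Si](C)(C)C(C)(C)C)[C@]2(C)[C@H]1CC2=O | intermediate
10 | 3-methylbut-1-yne | CC(C)C#C | starting material
11 | cis-fused 1-(tert-butyldimethylsilyloxy)-15-noreudesm-7-ene-4,9-dione | O=C1CC[C@H](O[Si](C)(C)C(C)(C)C)[C@]2(C)[C@H]1CC(C(C)C)=CC2=O | intermediate (not isolated)
12 | trans-fused 1-(tert-butyldimethylsilyloxy)-15-noreudesm-7-ene-4,9-dione | O=C1CC[C@H](O[Si](C)(C)C(C)(C)C)[C@]2(C)[C@@H]1CC(C(C)C)=CC2=O | intermediate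
13 | 1-(tert-butyldimethylsilyloxy)eudesma-4(15),7-dien-9-one | C=C1CC[C@H](O[Si](C)(C)C(C)(C)C)[C@]2(C)[C@@H]1CC(C(C)C)=CC2=O | intermediate
14 | 1-(tert-butyldimethylsilyloxy)-4,15-dihydroxyeudesm-7-en-9-one | OC[C@]1(O)CC[C@H](O[Si](C)(C)C(C)(C)C)[C@]2(C)[C@@H]1CC(C(C)C)=CC2=O | intermediate
15 | 1-(tert-butyldimethylsilyloxy)-4,9,15-tris(triethylsilyloxy)eudesma-6,8-diene | CC[Si](CC)(CC)OC[C@]1(O[Si](CC)(CC)CC)CC[C@H](O[Si](C)(C)C(C)(C)C)[C@]2(C)[C@@H]1C=C(C(C)C)C=C2O[Si](CC)(CC)CC | intermediate
16 | 1-(tert-butyldimethylsilyloxy)-6,9-epidioxy-4,9,15-tris(triethylsilyloxy)eudesm-7-ene | CC[Si](CC)(CC)OC[C@]1(O[Si](CC)(CC)CC)CC[C@H](O[Si](C)(C)C(C)(C)C)[C@]2(C)[C@@H]1[C@@H]3OO[C@@]2(O[Si](CC)(CC)CC)C=C3C(C)C | intermediate (not isolated)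
17 | 1-(tert-butyldimethylsilyloxy)-4,15-bis(triethylsilyloxy)-6-(triethylsilylperoxy)eudesm-7-en-9-one | CC[Si](CC)(CC)OC[C@]1(O[Si](CC)(CC)CC)CC[C@H](O[Si](C)(C)C(C)(C)C)[C@]2(C)[C@@H]1[C@H](OO[Si](CC)(CC)CC)C(C(C)C)=CC2=O | intermediate (not isolated)
18 | 1-(tert-butyldimethylsilyloxy)-4,6,15-tris(triethylsilyloxy)eudesm-7-en-9-one | CC[Si](CC)(CC)OC[C@]1(O[Si](CC)(CC)CC)CC[C@H](O[Si](C)(C)C(C)(C)C)[C@]2(C)[C@@H]1[C@H](O[Si](CC)(CC)CC)C(C(C)C)=CC2=O | intermediate
19 | 1-(tert-butyldimethylsilyloxy)-4,6,15-tris(triethylsilyloxy)eudesm-7-en-9-ol | CC[Si](CC)(CC)OC[C@]1(O[Si](CC)(CC)CC)CC[C@H](O[Si](C)(C)C(C)(C)C)[C@]2(C)[C@@H]1[C@H](O[Si](CC)(CC)CC)C(C(C)C)=C[C@H]2O | intermediate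
20 | 1-(tert-butyldimethylsilyloxy)-4,6,15-tris(triethylsilyloxy)eudesman-9-ol | CC[Si](CC)(CC)OC[C@]1(O[Si](CC)(CC)CC)CC[C@H](O[Si](C)(C)C(C)(C)C)[C@]2(C)[C@@H]1[C@H](O[Si](CC)(CC)CC)[C@H](C(C)C)C[C@H]2O | intermediate
21 | 1-(tert-butyldimethylsilyloxy)eudesmane-4,6,9,15-tetrol | OC[C@]1(O)CC[C@H](O[Si](C)(C)C(C)(C)C)[C@]2(C)[C@@H]1[C@H](O)[C@H](C(C)C)C[C@H]2O | intermediate
22 | (E)-cinnamonitrile | N#C/C=C/c1ccccc1 | starting material
23 | methyl (E)-cinnamimidate hydrochloride | COC(=[NH2+])/C=C/c1ccccc1.[Cl-] | intermediate (not isolated)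
24 | trimethyl orthocinnamate, (E)-(3,3,3-trimethoxyprop-1-en-1-yl)benzene | COC(OC)(OC)/C=C/c1ccccc1 | intermediate
25 | 1-O-(tert-butyldimethylsilyl) ether of the target orthocinnamate | CC(C)[C@@H]1C[C@@H](O)[C@@]2(C)[C@@H]3[C@@H]1O[C@]1(/C=C/c4ccccc4)OC[C@@]3(CC[C@@H]2O[Si](C)(C)C(C)(C)C)O1 | intermediate
26 | CNP0252898.2, eudesmane-1,4,6,9,15-pentol 4,6,15-orthocinnamate | CC(C)[C@@H]1C[C@@H](O)[C@@]2(C)[C@@H]3[C@@H]1O[C@]1(/C=C/c4ccccc4)OC[C@@]3(CC[C@@H]2O)O1 | target

**Count**

Total steps: 17. Longest linear sequence: 16 (steps 1–14, 16, 17); step 15 is the one-step side branch to 24.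

**Steps most likely to fail**

Step 7 (proposed new method). The alkyne may oligomerise on nickel faster than it couples with the ketone, the alkylnickel intermediate may undergo β-hydride elimination, or the C5 equilibration may stop short of the trans isomer. The fallback uses known chemistry, sets out from 6 and returns at 12; ring B is then closed by aldol condensation. Copper-catalysed conjugate addition of CH2=CHMgBr to 6 (CuBr·SMe2, TMSCl, THF, −78 °C), anti to the silyloxy group, would give the trimethylsilyl enol ether of the 3-vinyl ketone F1 with C10 in place. Its lithium enolate (MeLi) would be alkylated at C5 with 2-(bromomethyl)-3-methylbut-1-ene to the diene ketone F2. Wacker oxidation (PdCl2, CuCl, O2, DMF/H2O) of the monosubstituted vinyl group would give the methyl ketone F3. Ozonolysis (O3, then Me2S) of the remaining 1,1-disubstituted alkene would give the triketone F4. Aldol condensation (KOH, MeOH) of the acetyl methyl (C8) onto the isopropyl ketone (C7) is the only mode that can dehydrate to a conjugated enone and, with equilibration at C5, would give 12.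

Step 11. The photooxygenation may give ene products at the isopropyl group, lose the migrating silyl group, or show poor facial selectivity; an exocyclic dienol ether from step 10 would not cycloadd at all.

Step 16. Closure onto the hindered tertiary O4 may stall at a mixed monocyclic or bicyclic orthoester, or the acid may open the cinnamyl orthoester again. The fallback sets out from 21 and returns at 25. Selective acylation of the primary C15–OH with cinnamoyl chloride (2,4,6-collidine, CH2Cl2, −78 °C) would give the 15-O-cinnamate F5. Acid-catalysed dehydrative cyclisation of this rigid hydroxy ester (CSA, benzene, reflux through 4 Å molecular sieves) would then close the cage to 25, as is known for esters flanked by a fixed diol.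

**Further compounds**

F1 | step 7 | (4S)-4-(tert-butyldimethylsilyloxy)-3-methyl-3-vinyl-1-(trimethylsilyloxy)cyclohexene, vinyl trans to the silyloxy group | C=C[C@@]1(C)C=C(O[Si](C)(C)C)CC[C@@H]1O[Si](C)(C)C(C)(C)C
F2 | step 7 | 4-(tert-butyldimethylsilyloxy)-3-methyl-2-(3-methyl-2-methylenebutyl)-3-vinylcyclohexanone | C=C[C@@]1(C)[C@H](CC(=C)C(C)C)C(=O)CC[C@@H]1O[Si](C)(C)C(C)(C)C
F3 | step 7 | 3-acetyl-4-(tert-butyldimethylsilyloxy)-3-methyl-2-(3-methyl-2-methylenebutyl)cyclohexanone | CC(=O)[C@@]1(C)[C@H](CC(=C)C(C)C)C(=O)CC[C@@H]1O[Si](C)(C)C(C)(C)C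
F4 | step 7 | 3-acetyl-4-(tert-butyldimethylsilyloxy)-3-methyl-2-(3-methyl-2-oxobutyl)cyclohexanone | CC(=O)[C@@]1(C)[C@H](CC(=O)C(C)C)C(=O)CC[C@@H]1O[Si](C)(C)C(C)(C)C
F5 | step 16 | 15-O-cinnamate of 1-(tert-butyldimethylsilyloxy)eudesmane-4,6,9,15-tetrol | O=C(/C=C/c1ccccc1)OC[C@]1(O)CC[C@H](O[Si](C)(C)C(C)(C)C)[C@]2(C)[C@@H]1[C@H](O)[C@H](C(C)C)C[C@H]2O
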